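**Plan**
- Retrosynthesis: remove the O15 acetyl and the C18 methyl ester, return C9–H/C11–H2 to a C9=C11 alkene and then to an 8,9-epoxy-11-ketone, and cut ring B at C9–C10 and C7–C8.
- Enabling feature: in ring B (C5–C10) the quaternary C10 is bonded to C9 (side chain), and C9 to C8 (methyl and oxygen). Ring B is therefore the adduct of a ring A vinylcyclohexene (diene C10=C5–C6=C7) and a methyl ynone (C8≡C9, acyl C11 on C9).
- Forward: ring A is made first (β-keto ester, enol triflate, vinyl diene). The side chain is made separately as the ynone. One cycloaddition joins them and closes ring B. Ring B is then adjusted, the ester cleaved and O15 acetylated.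
- Stereochemistry: C4 comes from an auxiliary-controlled enamine methylation and C13 from the (R)-3-methylglutarate half ester. C10 is relayed from C4 in the cycloaddition. C5, C8 and C9 follow from reagents approaching the face opposite the axial methyls on C4, C10 and C8.

Key step: step 10

Numbering: labdane numbering throughout (ring A = C1–C5, C10; ring B = C5–C10; C17 = methyl on C8; C18 = carboxyl carbon on C4; C19 = methyl on C4; C20 = methyl on C10; side chain C11–C16). In the target the C4, C8 and C10 methyls and the C9 side chain lie on one face; the carboxyl, 8-OH, H5 and H9 lie on the other.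

Assumption: in step 2 the D-valine-derived lithio-enamine, with HMPA as lithium ligand, is taken to be methylated on the face that gives the S quaternary centre; this alkylation is known to reverse its facial sense when the ligand is changed to an ether (or the L-auxiliary is used), so the S ketone is accessible either way.

**Step 1**
Reactants: 1 methyl 2-oxocyclohexane-1-carboxylate; 2 D-valine tert-butyl ester
Product: 3 methyl 2-{[(2R)-1-tert-butoxy-3-methyl-1-oxobutan-2-yl]amino}cyclohex-1-ene-1-carboxylate
Conditions: BF3·OEt2 (cat.), toluene, reflux, azeotropic removal of water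
Reagents that add atoms: none
Why: Condensation of a β-keto ester with a primary amine gives the hydrogen-bonded enamino ester (enamine formation), which carries the chiral auxiliary next to the carbon to be alkylated.

**Step 2**
Reactants: 3 methyl 2-{[(2R)-1-tert-butoxy-3-methyl-1-oxobutan-2-yl]amino}cyclohex-1-ene-1-carboxylate
Product: 6 methyl (1S)-1-methyl-2-oxocyclohexane-1-carboxylate, via lithiated enamine 4 (not isolated), via methylated ketimine 5 (not isolated)
Conditions: LiN(i-Pr)2, toluene, −78 °C; HMPA (1 equiv); MeI, −78 → −40 °C; then 10% aq. citric acid, rt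
Reagents that add atoms: iodomethane, CI; water, O
Why: Auxiliary-controlled alkylation of the chelated lithio-enamine of an α-substituted β-keto ester: methyl iodide should enter on the Re face of the ester-bearing ring carbon, setting the C4 quaternary centre, and mild acid hydrolysis of the ketimine returns the ketone and the auxiliary.

**Step 3**
Reactants: 6 methyl (1S)-1-methyl-2-oxocyclohexane-1-carboxylate
Product: 8 methyl (1S)-1,3-dimethyl-2-oxocyclohexane-1-carboxylate (both C3 epimers), via lithium enolate 7 (not isolated)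
Conditions: LiN(i-Pr)2, THF, −78 °C; MeI, −78 → 0 °C
Reagents that add atoms: iodomethane, CI
Why: Only C3 is enolisable, so kinetic enolate alkylation places the future C20 methyl beside the ketone; the C3 configuration is irrelevant because this carbon becomes sp2 in the next step.

**Step 4**
Reactants: 8 methyl (1S)-1,3-dimethyl-2-oxocyclohexane-1-carboxylate
Product: 10 methyl (1S)-1,3-dimethyl-2-{[(trifluoromethyl)sulfonyl]oxy}cyclohex-2-ene-1-carboxylate, via potassium enolate 9 (not isolated)
Conditions: KN(SiMe3)2, THF, −78 → 0 °C; PhNTf2, −78 °C → rt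
Reagents that add atoms: N-phenylbis(trifluoromethanesulfonimide), FC(F)(F)S(=O)(=O)N(c1ccccc1)S(=O)(=O)C(F)(F)F
Why: Removal of the single α-hydrogen gives the tetrasubstituted enolate, which is O-sulfonylated (enol triflate formation) as is routine for 2,2,6-trisubstituted cyclohexanones.

**Step 5**
Reactants: 10 methyl (1S)-1,3-dimethyl-2-{[(trifluoromethyl)sulfonyl]oxy}cyclohex-2-ene-1-carboxylate
Product: 11 methyl (1S)-2-ethenyl-1,3-dimethylcyclohex-2-ene-1-carboxylate
Conditions: tributyl(vinyl)stannane, Pd(PPh3)4 (5 mol %), LiCl, THF, reflux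
Reagents that add atoms: tributyl(vinyl)stannane, CCCC[Sn](CCCC)(CCCC)C=C
Why: Stille coupling of a hindered cyclohexenyl triflate with a vinylstannane is a standard entry to 1-vinylcyclohexenes and leaves the quaternary ester untouched.

**Step 6**
Reactants: 12 methyl hydrogen (R)-3-methylglutarate
Product: 13 methyl (3R)-5-hydroxy-3-methylpentanoate
Conditions: BH3·SMe2, THF, 0 °C → rt; MeOH quench; crude product used at once
Reagents that add atoms: none
Why: Borane reduces the carboxylic acid chemoselectively in the presence of the methyl ester (chemoselective borane reduction), so the acid terminus becomes C15 and the stereocentre is untouched.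

**Step 7**
Reactants: 13 methyl (3R)-5-hydroxy-3-methylpentanoate
Product: 14 methyl (3R)-5-[(tert-butyldimethylsilyl)oxy]-3-methylpentanoate
Conditions: TBSCl, imidazole, DMF, 0 °C → rt
Reagents that add atoms: tert-butyldimethylsilyl chloride, CC(C)(C)[Si](C)(C)Cl
Why: Silylation of the primary alcohol prevents lactonisation and gives an O15 ether that should survive the organometallic, Lewis acid, peracid, hydrazine and thiolate steps.

**Step 8**
Reactants: 14 methyl (3R)-5-[(tert-butyldimethylsilyl)oxy]-3-methylpentanoate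
Product: 15 (3R)-5-[(tert-butyldimethylsilyl)oxy]-N-methoxy-N,3-dimethylpentanamide
Conditions: MeNH(OMe)·HCl, i-PrMgCl, THF, −20 → 0 °C
Reagents that add atoms: N,O-dimethylhydroxylamine hydrochloride, CNOC.Cl
Why: Aminolysis of the methyl ester by the chloromagnesium amide made in the flask gives the Weinreb amide directly (Weinreb amide formation).

**Step 9**
Reactants: 15 (3R)-5-[(tert-butyldimethylsilyl)oxy]-N-methoxy-N,3-dimethylpentanamide
Product: 17 (6R)-8-[(tert-butyldimethylsilyl)oxy]-6-methyloct-2-yn-4-one, via magnesium chelate 16 (not isolated)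
Conditions: 1-propynylmagnesium bromide, THF, 0 °C; aq. NH4Cl
Reagents that add atoms: 1-propynylmagnesium bromide, CC#C[Mg]Br
Why: Weinreb ketone synthesis: the chelated tetrahedral adduct survives until work-up, so the alkynyl Grignard reagent adds once and no conjugate addition to the ynone can follow.

**Step 10**
Reactants: 11 methyl (1S)-2-ethenyl-1,3-dimethylcyclohex-2-ene-1-carboxylate; 17 (6R)-8-[(tert-butyldimethylsilyl)oxy]-6-methyloct-2-yn-4-one
Product: 18 methyl (4S,10R,13R)-15-[(tert-butyldimethylsilyl)oxy]-11-oxolabda-5,8-dien-18-oate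
Conditions: 17, EtAlCl2 (1.1 equiv), CH2Cl2, −78 °C; then 11 (1.5 equiv), −78 → −20 °C; Et3N, then aq. NaHCO3
Reagents that add atoms: none
Why: The ynone, activated as its EtAlCl2 complex, adds as the 2π component across the s-cis diene C10=C5–C6=C7 in a concerted but asynchronous [4+2] cycloaddition in which C7–C8 bonding runs ahead of C9–C10; the closest known reactions are Lewis acid promoted Diels–Alder additions of acetylenic ketones and the addition of acetylenic esters to 2,6,6-trimethyl-1-vinylcyclohexene. Ring B closes as a six-membered 1,4-cyclohexadiene by intermolecular [4+2] ring formation, with both new bonds (C7–C8 and C9–C10) in that ring and the side chain already on C9. The only new stereocentre, quaternary C10, is controlled by C4: in the planar s-cis diene the flat ester should take the pseudoequatorial site beside C6–H and the C4 methyl should stand pseudoaxial, so the ynone bonds to C10 on the face opposite that methyl and C20 ends syn to C19. Regioselectivity is also needed and is secured by the diene polarity, since the unsubstituted terminus C7 carries the largest HOMO coefficient and attacks the β-carbon C8 while positive charge builds at the fully substituted C10, a preference the Lewis acid sharpens. The low temperature and the proton-scavenging aluminium reagent should keep the acid-sensitive diene from isomerising, and the C10 epimer, a diastereomer, would be removed by chromatography.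

**Step 11**
Reactants: 18 methyl (4S,10R,13R)-15-[(tert-butyldimethylsilyl)oxy]-11-oxolabda-5,8-dien-18-oate
Product: 19 methyl (4S,5S,10R,13R)-15-[(tert-butyldimethylsilyl)oxy]-11-oxolabd-8-en-18-oate
Conditions: H2 (1 atm, one equivalent taken up), 10% Pd/C, EtOAc, rt
Reagents that add atoms: none
Why: Heterogeneous hydrogenation should saturate the trisubstituted C5=C6 in preference to the tetrasubstituted, twisted C8=C9 enone, as is known for 5,8-diene adducts of this vinylcyclohexene type, and hydrogen reaches C5 from the face opposite the C10 and C4 methyls, giving the trans ring fusion.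

**Step 12**
Reactants: 19 methyl (4S,5S,10R,13R)-15-[(tert-butyldimethylsilyl)oxy]-11-oxolabd-8-en-18-oate
Product: 20 methyl (4S,5S,8S,9R,10R,13R)-15-[(tert-butyldimethylsilyl)oxy]-8,9-epoxy-11-oxolabdan-18-oate
Conditions: mCPBA, CH2Cl2, 0 °C
Reagents that add atoms: 3-chloroperoxybenzoic acid, OOC(=O)c1cccc(Cl)c1
Why: The acyl group is twisted out of conjugation, so C8=C9 reacts as an isolated tetrasubstituted alkene in a Prilezhaev epoxidation, and the peracid approaches anti to the axial C10 methyl, which fixes the C8–O configuration.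

**Step 13**
Reactants: 20 methyl (4S,5S,8S,9R,10R,13R)-15-[(tert-butyldimethylsilyl)oxy]-8,9-epoxy-11-oxolabdan-18-oate
Product: 23 methyl (4S,5S,8S,10R,13S)-15-[(tert-butyldimethylsilyl)oxy]-8-hydroxylabd-9(11)-en-18-oate, via epoxy hydrazone 21 (not isolated), via alkenyl diazene 22 (not isolated)
Conditions: N2H4·H2O (3 equiv), AcOH (cat.), MeOH, 0 °C → rt
Reagents that add atoms: none
Why: Wharton transposition: the hydrazone opens the epoxide at C9–O to an alkenyl diazene that loses nitrogen, which removes the C11 oxygen and leaves the tertiary C8–O bond and its configuration intact, as known for ring epoxides bearing a side-chain ketone.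

**Step 14**
Reactants: 23 methyl (4S,5S,8S,10R,13S)-15-[(tert-butyldimethylsilyl)oxy]-8-hydroxylabd-9(11)-en-18-oate
Product: 24 methyl (4S,5S,8S,9S,10R,13S)-15-[(tert-butyldimethylsilyl)oxy]-8-hydroxylabdan-18-oate
Conditions: H2 (1 atm), [Ir(cod)(PCy3)(py)]PF6 (5 mol %), CH2Cl2, rt
Reagents that add atoms: none
Why: Hydroxyl-directed homogeneous hydrogenation: the C8 hydroxyl lies on the face opposite the axial C8 and C10 methyls and delivers hydrogen to C9 on that same open face, setting H9 anti to C20 without allylic C–O hydrogenolysis.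

**Step 15**
Reactants: 24 methyl (4S,5S,8S,9S,10R,13S)-15-[(tert-butyldimethylsilyl)oxy]-8-hydroxylabdan-18-oate
Product: 25 (4S,5S,8S,9S,10R,13S)-15-[(tert-butyldimethylsilyl)oxy]-8-hydroxylabdan-18-oic acid
Conditions: NaSEt, DMF, 100 °C; 1 M HCl work-up
Reagents that add atoms: none
Why: Nucleophilic ester dealkylation: the thiolate attacks the methyl carbon in an SN2 step and so bypasses the hindered carbonyl on quaternary C4, leaving the tertiary alcohol untouched.

**Step 16**
Reactants: 25 (4S,5S,8S,9S,10R,13S)-15-[(tert-butyldimethylsilyl)oxy]-8-hydroxylabdan-18-oic acid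
Product: 26 (4S,5S,8S,9S,10R,13S)-8,15-dihydroxylabdan-18-oic acid
Conditions: HF·pyridine, THF/pyridine, 0 °C → rt
Reagents that add atoms: none
Why: Buffered fluoride desilylation frees the primary O15 hydroxyl without ionising the tertiary C8 alcohol.

**Step 17**
Reactants: 26 (4S,5S,8S,9S,10R,13S)-8,15-dihydroxylabdan-18-oic acid
Product: 27 (4S,5S,8S,9S,10R,13S)-15-acetoxy-8-hydroxylabdan-18-oic acid
Conditions: Ac2O (1.5 equiv), pyridine, 0 °C → rt; aq. NaHCO3 work-up, then acidification
Reagents that add atoms: acetic anhydride, CC(=O)OC(C)=O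
Why: Chemoselective acetylation: only the primary alcohol is acylated, the tertiary C8 hydroxyl is inert without an acyl-transfer catalyst, and the hindered acid is recovered free after aqueous work-up.

**Compound list**
1 | methyl 2-oxocyclohexane-1-carboxylate | O=C1CCCCC1C(=O)OC | starting material
2 | D-valine tert-butyl ester (R configuration, free base) | CC(C)[C@@H](N)C(=O)OC(C)(C)C | starting material
3 | methyl 2-{[(2R)-1-tert-butoxy-3-methyl-1-oxobutan-2-yl]amino}cyclohex-1-ene-1-carboxylate | COC(=O)C1=C(N[C@H](C(C)C)C(=O)OC(C)(C)C)CCCC1 | intermediate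
4 | N-lithio derivative of 3 (lithiated enamine, not isolated) | COC(=O)C1=C(N([Li])[C@H](C(C)C)C(=O)OC(C)(C)C)CCCC1 | intermediate
5 | tert-butyl N-[(2S)-2-(methoxycarbonyl)-2-methylcyclohexylidene]-D-valinate (methylated ketimine, not isolated) | COC(=O)[C@@]1(C)CCCCC1=N[C@H](C(C)C)C(=O)OC(C)(C)C | intermediate
6 | methyl (1S)-1-methyl-2-oxocyclohexane-1-carboxylate | COC(=O)[C@@]1(C)CCCCC1=O | intermediate
7 | lithium enolate of 6 (O–Li on C2, C2=C3; not isolated) | [Li]OC1=CCCC[C@]1(C)C(=O)OC | intermediate
8 | methyl (1S)-1,3-dimethyl-2-oxocyclohexane-1-carboxylate (both C3 epimers) | CC1CCC[C@](C)(C(=O)OC)C1=O | intermediate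
9 | potassium enolate of 8 (O–K on C2, C2=C3; not isolated) | [K]OC1=C(C)CCC[C@]1(C)C(=O)OC | intermediate
10 | methyl (1S)-1,3-dimethyl-2-{[(trifluoromethyl)sulfonyl]oxy}cyclohex-2-ene-1-carboxylate | FC(F)(F)S(=O)(=O)OC1=C(C)CCC[C@]1(C)C(=O)OC | intermediate
11 | methyl (1S)-2-ethenyl-1,3-dimethylcyclohex-2-ene-1-carboxylate (ring A diene) | C=CC1=C(C)CCC[C@]1(C)C(=O)OC | intermediate
12 | methyl hydrogen (R)-3-methylglutarate, (3R)-5-methoxy-3-methyl-5-oxopentanoic acid | OC(=O)C[C@@H](C)CC(=O)OC | starting material
13 | methyl (3R)-5-hydroxy-3-methylpentanoate | OCC[C@@H](C)CC(=O)OC | intermediate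
14 | methyl (3R)-5-[(tert-butyldimethylsilyl)oxy]-3-methylpentanoate | CC(C)(C)[Si](C)(C)OCC[C@@H](C)CC(=O)OC | intermediate
15 | (3R)-5-[(tert-butyldimethylsilyl)oxy]-N-methoxy-N,3-dimethylpentanamide | CC(C)(C)[Si](C)(C)OCC[C@@H](C)CC(=O)N(C)OC | intermediate
16 | bromomagnesium alkoxide of the tetrahedral propynyl adduct of 15 (magnesium chelate, not isolated) | CC(C)(C)[Si](C)(C)OCC[C@@H](C)CC(O[Mg]Br)(C#CC)N(C)OC | intermediate
17 | (6R)-8-[(tert-butyldimethylsilyl)oxy]-6-methyloct-2-yn-4-one (side-chain ynone) | CC#CC(=O)C[C@H](C)CCO[Si](C)(C)C(C)(C)C | intermediate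
18 | methyl (4S,10R,13R)-15-[(tert-butyldimethylsilyl)oxy]-11-oxolabda-5,8-dien-18-oate (ester on C4 anti to the C10 methyl) | CC(C)(C)[Si](C)(C)OCC[C@@H](C)CC(=O)C=1[C@]2(C)CCC[C@](C)(C(=O)OC)C2=CCC1C | intermediate
19 | methyl (4S,5S,10R,13R)-15-[(tert-butyldimethylsilyl)oxy]-11-oxolabd-8-en-18-oate (trans-fused) | CC(C)(C)[Si](C)(C)OCC[C@@H](C)CC(=O)C=1[C@]2(C)CCC[C@](C)(C(=O)OC)[C@H]2CCC1C | intermediate
20 | methyl (4S,5S,8S,9R,10R,13R)-15-[(tert-butyldimethylsilyl)oxy]-8,9-epoxy-11-oxolabdan-18-oate (epoxide oxygen anti to C20) | CC(C)(C)[Si](C)(C)OCC[C@@H](C)CC(=O)[C@]31[C@]2(C)CCC[C@](C)(C(=O)OC)[C@H]2CC[C@]1(C)O3 | intermediate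
21 | C11 hydrazone of 20 (epoxy hydrazone, not isolated) | CC(C)(C)[Si](C)(C)OCC[C@@H](C)CC(=NN)[C@]31[C@]2(C)CCC[C@](C)(C(=O)OC)[C@H]2CC[C@]1(C)O3 | intermediate
22 | methyl 15-[(tert-butyldimethylsilyl)oxy]-11-diazenyl-8-hydroxylabd-9(11)-en-18-oate (alkenyl diazene, not isolated) | CC(C)(C)[Si](C)(C)OCC[C@@H](C)CC(N=N)=C1[C@]2(C)CCC[C@](C)(C(=O)OC)[C@H]2CC[C@]1(C)O | intermediate
23 | methyl (4S,5S,8S,10R,13S)-15-[(tert-butyldimethylsilyl)oxy]-8-hydroxylabd-9(11)-en-18-oate | CC(C)(C)[Si](C)(C)OCC[C@@H](C)CC=C1[C@]2(C)CCC[C@](C)(C(=O)OC)[C@H]2CC[C@]1(C)O | intermediate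
24 | methyl (4S,5S,8S,9S,10R,13S)-15-[(tert-butyldimethylsilyl)oxy]-8-hydroxylabdan-18-oate | CC(C)(C)[Si](C)(C)OCC[C@@H](C)CC[C@H]1[C@]2(C)CCC[C@](C)(C(=O)OC)[C@H]2CC[C@]1(C)O | intermediate
25 | (4S,5S,8S,9S,10R,13S)-15-[(tert-butyldimethylsilyl)oxy]-8-hydroxylabdan-18-oic acid | CC(C)(C)[Si](C)(C)OCC[C@@H](C)CC[C@H]1[C@]2(C)CCC[C@](C)(C(=O)O)[C@H]2CC[C@]1(C)O | intermediate
26 | (4S,5S,8S,9S,10R,13S)-8,15-dihydroxylabdan-18-oic acid | OCC[C@@H](C)CC[C@H]1[C@]2(C)CCC[C@](C)(C(=O)O)[C@H]2CC[C@]1(C)O | intermediate
27 | (4S,5S,8S,9S,10R,13S)-15-acetoxy-8-hydroxylabdan-18-oic acid | CC(=O)OCC[C@@H](C)CC[C@H]1[C@]2(C)CCC[C@](C)(C(=O)O)[C@H]2CC[C@]1(C)O | target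

**Step count**
Total: 17 steps. Longest linear sequence: 13 steps (steps 1–5, then 10–17); the side-chain branch (steps 6–9) has 4.

**Steps most likely to fail**

Step 10. Two things may go wrong. First, the two faces of the diene may be poorly discriminated at C10, because the C4 methyl and ester differ only modestly in size. Second, the crowded s-cis geometry may make the cycloaddition slow enough for stepwise Lewis acid pathways (cyclobutene formation, proton loss from the allyl cation) to compete. The fallback sets out from triflate 10 and returns at adduct 18. Stille coupling of 10 with tributyl(1-ethoxyvinyl)stannane (Pd(PPh3)4, LiCl) would give methyl (1S)-2-(1-ethoxyethenyl)-1,3-dimethylcyclohex-2-ene-1-carboxylate F1. Dilute aqueous HCl would hydrolyse it to the acetylcyclohexene F2, and Et3SiOTf/Et3N would convert that into the 2-silyloxy diene F3. This much more electron-rich diene is the established kind of partner for hindered Diels–Alder reactions that create quaternary carbon. Its C6 substituent also presses on the pseudoequatorial site of C4, which should reinforce the conformer with the methyl axial. Cycloaddition of F3 with ynone 17, thermally or with a mild aluminium Lewis acid, would give the 6-silyloxy adduct F4. CsF/PhNTf2 would turn the silyl enol ether into the C6 enol triflate F5, and Pd(OAc)2/PPh3/HCO2H/Et3N reduction of that triflate would give 18.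

Step 13. Hydrazone formation at the ketone beside the fully substituted epoxide carbon may be slow, and the alkenyl diazene may decompose along radical side paths instead of giving the allylic alcohol cleanly. The fallback sets out from epoxy ketone 20 and returns at 24. SmI2 in THF/MeOH at −90 °C would cleave the C9–O bond to give the 8-hydroxy 11-ketone F6, with C9 protonated on the face away from the two axial methyls. NaBH4 would give the 8,11-diol F7. PhOC(S)Cl/pyridine would acylate only the secondary hydroxyl to the O-phenyl thionocarbonate F8. Bu3SnH/AIBN (Barton–McCombie deoxygenation) would then give 24.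

Step 11. On the metal surface C5=C6 may migrate into conjugation with the enone before it is reduced, leading to over-reduction or loss of the trans ring fusion. The fallback sets out from 18 and returns at 19 with no new compound (none, F0). It is a radical hydrogen-atom-transfer hydrogenation with Mn(dpm)3, PhSiH3 and t-BuOOH in i-PrOH. This adds hydrogen to C6 first and lets the tertiary C5 radical take up its hydrogen on the open face, giving the thermodynamically preferred trans-fused ring; the tetrasubstituted enone should react far more slowly.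

**Further compounds**
F1 | step 10 | methyl (1S)-2-(1-ethoxyethenyl)-1,3-dimethylcyclohex-2-ene-1-carboxylate | CCOC(=C)C1=C(C)CCC[C@]1(C)C(=O)OC
F2 | step 10 | methyl (1S)-2-acetyl-1,3-dimethylcyclohex-2-ene-1-carboxylate | CC(=O)C1=C(C)CCC[C@]1(C)C(=O)OC
F3 | step 10 | methyl (1S)-1,3-dimethyl-2-{1-[(triethylsilyl)oxy]ethenyl}cyclohex-2-ene-1-carboxylate | C=C(O[Si](CC)(CC)CC)C1=C(C)CCC[C@]1(C)C(=O)OC
F4 | step 10 | methyl (4S,10R,13R)-15-[(tert-butyldimethylsilyl)oxy]-11-oxo-6-[(triethylsilyl)oxy]labda-5,8-dien-18-oate | CC(C)(C)[Si](C)(C)OCC[C@@H](C)CC(=O)C=1[C@]2(C)CCC[C@](C)(C(=O)OC)C2=C(O[Si](CC)(CC)CC)CC1C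
F5 | step 10 | methyl (4S,10R,13R)-15-[(tert-butyldimethylsilyl)oxy]-11-oxo-6-{[(trifluoromethyl)sulfonyl]oxy}labda-5,8-dien-18-oate | CC(C)(C)[Si](C)(C)OCC[C@@H](C)CC(=O)C=1[C@]2(C)CCC[C@](C)(C(=O)OC)C2=C(OS(=O)(=O)C(F)(F)F)CC1C
F6 | step 13 | methyl (4S,5S,8S,9S,10R,13R)-15-[(tert-butyldimethylsilyl)oxy]-8-hydroxy-11-oxolabdan-18-oate | CC(C)(C)[Si](C)(C)OCC[C@@H](C)CC(=O)[C@H]1[C@]2(C)CCC[C@](C)(C(=O)OC)[C@H]2CC[C@]1(C)O
F7 | step 13 | methyl 15-[(tert-butyldimethylsilyl)oxy]-8,11-dihydroxylabdan-18-oate (ring stereochemistry as in 24, both C11 epimers) | CC(C)(C)[Si](C)(C)OCC[C@@H](C)CC(O)[C@H]1[C@]2(C)CCC[C@](C)(C(=O)OC)[C@H]2CC[C@]1(C)O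
F8 | step 13 | methyl 15-[(tert-butyldimethylsilyl)oxy]-8-hydroxy-11-[(phenoxycarbonothioyl)oxy]labdan-18-oate (ring stereochemistry as in 24, both C11 epimers) | CC(C)(C)[Si](C)(C)OCC[C@@H](C)CC(OC(=S)Oc3ccccc3)[C@H]1[C@]2(C)CCC[C@](C)(C(=O)OC)[C@H]2CC[C@]1(C)O
F0 | step 11 | none | none
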